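**Assumption:** Malabaricone C (1-(2,6-dihydroxyphenyl)-9-(3,4-dihydroxyphenyl)nonan-1-one) has no stereocenters, so there is no enantiomer to set. Both aromatic rings come from commercial materials, so no rings are formed in the route.

**Retrosynthesis**
- Global demethylation of the four aryl methyl ethers (BBr3) gives the tetramethyl ether **8**.
- Hydrogenation of the C=C of **7** gives **8**. The internal alkene is disconnected by olefin cross-metathesis between methyl eugenol **6** and the terminal alkene ketone **5**.
- The aryl ketone in **5** is disconnected by addition of 2,6-dimethoxyphenyllithium, made by directed ortho-lithiation of 1,3-dimethoxybenzene **4**, to the Weinreb amide **3** of 7-octenoic acid **1**.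

---

**Step 1**
Reactants: 1 (7-octenoic acid); 2 (N,O-dimethylhydroxylamine hydrochloride)
Product: 3 (N-methoxy-N-methyloct-7-enamide, the Weinreb amide)
Conditions: CDI, CH2Cl2, rt; then 2, rt (or EDC·HCl, HOBt, iPr2NEt)
Reagents that add atoms: N,O-dimethylhydroxylamine (2), CONC (as its HCl salt)
Why: Carboxylic acid activation followed by amide coupling gives a Weinreb amide, which stops cleanly at the ketone stage in the next step. The terminal alkene is untouched.

**Step 2**
Reactants: 4 (1,3-dimethoxybenzene); 3
Product: 5 (1-(2,6-dimethoxyphenyl)oct-7-en-1-one)
Conditions: 4, n-BuLi, THF, 0 °C to rt, 2 h; then 3, −78 °C to rt; NH4Cl work-up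
Reagents that add atoms: none (n-BuLi only deprotonates; the aryl group comes from 4)
Why: Directed ortho-metalation between the two OMe groups gives 2,6-dimethoxyphenyllithium. This adds to the Weinreb amide to form a chelated tetrahedral intermediate, which collapses to the ketone on work-up. This is a Weinreb ketone synthesis with no over-addition.

**Step 3**
Reactants: 5; 6 (methyl eugenol, 4-allyl-1,2-dimethoxybenzene)
Product: 7 ((E/Z)-1-(2,6-dimethoxyphenyl)-9-(3,4-dimethoxyphenyl)non-7-en-1-one)
Conditions: Hoveyda–Grubbs II (5 mol %), 1,4-benzoquinone (10 mol %), CH2Cl2, 40 °C, 12 h; 6 (2–3 equiv)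
Reagents that add atoms: none (the catalyst and additive do not end up in the product; ethylene is lost)
Why: Olefin cross-metathesis between two terminal alkenes, with excess 6 to favor the cross product over the homodimer of 5. Benzoquinone suppresses Ru–H alkene isomerization, which would scramble the chain length. The alkene geometry is irrelevant because it is reduced next.

**Step 4**
Reactants: 7
Product: 8 (1-(2,6-dimethoxyphenyl)-9-(3,4-dimethoxyphenyl)nonan-1-one)
Conditions: H2 (1 atm), 10% Pd/C, EtOAc, rt
Reagents that add atoms: none (H2 adds only hydrogen)
Why: Catalytic hydrogenation saturates the disubstituted alkene. The hindered, electron-rich aryl ketone and the aryl methyl ethers are inert under neutral, 1 atm conditions. No stereocenter is formed.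

**Step 5**
Reactants: 8
Product: 9 (malabaricone C)
Conditions: BBr3 (6–8 equiv), CH2Cl2, −78 °C to rt, 12 h; aqueous work-up
Reagents that add atoms: none (after hydrolysis the four O–CH3 groups are replaced by O–H; BBr3 leaves no atoms in the product)
Why: BBr3 cleaves aryl methyl ethers by Lewis-acid activation and bromide attack (O-demethylation). Excess reagent removes all four methyls, including the two chelated to the ketone. The saturated alkyl chain and the aryl ketone survive.

---

**Final check**
- Chain: C(=O) plus eight CH2 groups is nine carbons in the chain, matching the target.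
- Step 3 carbon count: the ArCH2CH= unit from 6 plus =CH(CH2)5C(=O) from 5 gives eight carbons between the aryl ring and C=O after hydrogenation. This matches the target's CCCCCCCC.
- Rings and substituents: the ketone aryl ring carries 2,6-(OH)2 and the other ring carries 3,4-(OH)2, as in the target SMILES.
- Stereochemistry: none in the target, and none is created.

---

**Compound list**

| # | Name | SMILES | Role |
|---|---|---|---|
| 1 | 7-Octenoic acid | C=CCCCCCC(=O)O | starting material |
| 2 | N,O-Dimethylhydroxylamine hydrochloride | CONC.Cl | starting material |
| 3 | N-Methoxy-N-methyloct-7-enamide | C=CCCCCCC(=O)N(C)OC | intermediate |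
| 4 | 1,3-Dimethoxybenzene | COc1cccc(OC)c1 | starting material |
| 5 | 1-(2,6-Dimethoxyphenyl)oct-7-en-1-one | C=CCCCCCC(=O)c1c(OC)cccc1OC | intermediate |
| 6 | Methyl eugenol (4-allyl-1,2-dimethoxybenzene) | C=CCc1ccc(OC)c(OC)c1 | starting material |
| 7 | 1-(2,6-Dimethoxyphenyl)-9-(3,4-dimethoxyphenyl)non-7-en-1-one (E/Z) | COc1ccc(CC=CCCCCCC(=O)c2c(OC)cccc2OC)cc1OC | intermediate |
| 8 | 1-(2,6-Dimethoxyphenyl)-9-(3,4-dimethoxyphenyl)nonan-1-one | COc1ccc(CCCCCCCCC(=O)c2c(OC)cccc2OC)cc1OC | intermediate |
| 9 | Malabaricone C | O=C(CCCCCCCCc1ccc(O)c(O)c1)c1c(O)cccc1O | target |

**Total steps:** 5. **Longest linear sequence:** 5 (1 → 3 → 5 → 7 → 8 → 9).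

**Three steps most likely to fail**
1. **Step 3 (cross-metathesis):** Ru–H isomerization, homodimer formation, or low conversion with the hindered ketone alkene.
   - Fallback: replace steps 3–4 with hydroboration/Suzuki coupling. Use the 8-nonenoic acid analogue of 5, hydroborate with 9-BBN, and couple with 4-bromo-1,2-dimethoxybenzene (Pd(dppf)Cl2, K3PO4). This gives **8** directly.
2. **Step 5 (BBr3 global demethylation):** Incomplete demethylation, boron-catechol complexes that are hard to hydrolyze, and oxidation of the catechol on work-up.
   - Fallback: change the protecting group strategy to benzyl ethers on both rings (made from 1,3-bis(benzyloxy)benzene and 4-allyl-1,2-bis(benzyloxy)benzene). Then one hydrogenolysis over Pd/C removes all benzyls and saturates the alkene.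
3. **Step 2 (aryllithium addition):** The hindered 2,6-dimethoxyphenyllithium may add incompletely, or incompletely lithiated arene may lower the yield.
   - Fallback: add the aryllithium to 7-octenal to give the secondary alcohol, then oxidize it (Dess–Martin periodinane) to the ketone **5**. This avoids the Weinreb amide and step 1.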